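Atom labels: C1 = lactone C=O, C2 = ring carbon carrying the benzyl group, C3 = ring carbon carrying the carbinol side chain, C4 = ring OCH2, C7 = carbinol carbon. Taking the ring oxygen out of the butyrolactone (retro-Baeyer–Villiger) leaves a cyclobutanone C1–C2–C3–C4, and this is cut into a ketene (C1=C2) and a vinyl group (C3=C4). One [2+2] cycloaddition of an arylmethyl(chloro)ketene to an (S)-1-arylallyl silyl ether thus forms C1–C4 and C2–C3, closes the four-membered ring and lets C7 set C3; chlorine on C2 later steers the ring expansion. The precursors are the TBS ether of (S)-1-(3,4-dimethoxyphenyl)allyl alcohol and a 2-chloro-3-arylpropanoyl chloride whose phenol is silylated.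

Key step: step 7

Remark: TBS = tert-butyldimethylsilyl; the target is read as the (3R,4R)-trans lactone with an (S)-configured C7; the C2 centre of 10 and 11 is racemic on purpose, since it becomes trigonal in the ketene.

Step 1
Reactants: 1 veratraldehyde (3,4-dimethoxybenzaldehyde); 2 vinylmagnesium bromide
Product: 3 rac-1-(3,4-dimethoxyphenyl)prop-2-en-1-ol
Conditions: THF, 0 °C; then aq NH4Cl
Reagents that add atoms: none
Why: Grignard 1,2-addition of the vinyl nucleophile to a non-enolisable aryl aldehyde should give the racemic allylic alcohol, which is resolved in the next step.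

Step 2
Reactants: 3 rac-1-(3,4-dimethoxyphenyl)prop-2-en-1-ol
Product: 4 (S)-1-(3,4-dimethoxyphenyl)prop-2-en-1-ol
Conditions: Novozym 435 (immobilised Candida antarctica lipase B), isopropenyl acetate, PhMe, 40 °C, stopped slightly beyond half conversion
Reagents that add atoms: none
Why: Enzymatic kinetic resolution by lipase-catalysed transesterification: with aryl as the large and vinyl as the medium group the enzyme should acylate the (R)-alcohol, so the (S)-alcohol that defines C7 remains and is separated from the (R)-acetate by chromatography.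

Step 3
Reactants: 4 (S)-1-(3,4-dimethoxyphenyl)prop-2-en-1-ol
Product: 5 (S)-tert-butyl{[1-(3,4-dimethoxyphenyl)prop-2-en-1-yl]oxy}dimethylsilane
Conditions: TBSCl, imidazole, DMF, rt
Reagents that add atoms: tert-butyldimethylsilyl chloride, CC(C)(C)[Si](C)(C)Cl
Why: Silyl ether formation under mildly basic conditions should protect the secondary alcohol without ionising the electron-rich benzylic allylic C–O bond, so C7 is untouched.

Step 4
Reactants: 6 dihydroferulic acid [3-(4-hydroxy-3-methoxyphenyl)propanoic acid]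
Product: 8 3-[4-(tert-butyldimethylsilyloxy)-3-methoxyphenyl]propanoic acid, via bis-silylated ester 7 (not isolated)
Conditions: TBSCl (2.3 equiv), imidazole, DMF, rt; then AcOH/THF/H2O, rt
Reagents that add atoms: tert-butyldimethylsilyl chloride, CC(C)(C)[Si](C)(C)Cl
Why: Silylation of phenol and acid followed by selective hydrolysis of the far more labile silyl ester should leave the aryl silyl ether; silyl is preferred to benzyl on the phenol because a final hydrogenolysis would endanger the C7 benzylic C–O bond, whereas one fluoride treatment can remove both silyl groups.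

Step 5
Reactants: 8 3-[4-(tert-butyldimethylsilyloxy)-3-methoxyphenyl]propanoic acid
Product: 10 rac-2-chloro-3-[4-(tert-butyldimethylsilyloxy)-3-methoxyphenyl]propanoic acid, via dilithium enediolate 9 (not isolated)
Conditions: LiN(iPr)2 (LDA, 2.2 equiv), THF, −78 → 0 °C; cannulated into CCl4, THF, −78 °C; then cold 1 M HCl
Reagents that add atoms: carbon tetrachloride, ClC(Cl)(Cl)Cl
Why: α-Chlorination of a carboxylic acid dianion with CCl4 as positive-chlorine donor should place chlorine on C2 without touching the electron-rich ring that chlorine-type electrophiles would attack; the new centre is racemic and is erased in the ketene.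

Step 6
Reactants: 10 rac-2-chloro-3-[4-(tert-butyldimethylsilyloxy)-3-methoxyphenyl]propanoic acid
Product: 11 rac-2-chloro-3-[4-(tert-butyldimethylsilyloxy)-3-methoxyphenyl]propanoyl chloride
Conditions: (COCl)2, DMF (cat.), CH2Cl2, 0 °C → rt; volatiles removed, used crude
Reagents that add atoms: oxalyl chloride, O=C(Cl)C(=O)Cl
Why: Acid chloride formation through the Vilsmeier-type chloroiminium intermediate proceeds under mild conditions that the aryl silyl ether and the α-chlorine should tolerate.

Step 7
Reactants: 5 (S)-tert-butyl{[1-(3,4-dimethoxyphenyl)prop-2-en-1-yl]oxy}dimethylsilane; 11 rac-2-chloro-3-[4-(tert-butyldimethylsilyloxy)-3-methoxyphenyl]propanoyl chloride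
Product: 13 (2RS,3R)-2-chloro-2-[4-(tert-butyldimethylsilyloxy)-3-methoxybenzyl]-3-[(S)-(tert-butyldimethylsilyloxy)(3,4-dimethoxyphenyl)methyl]cyclobutan-1-one, via benzylic chloroketene 12 (not isolated)
Conditions: 11 (2.5 equiv) added over 12 h by syringe pump to 5 and Et3N (3 equiv), PhMe (1 M in 5), 80 °C; unreacted 5 recovered
Reagents that add atoms: none
Why: Et3N removes HCl from 11 to give ketene 12, whose electrophilic carbonyl carbon C1 engages the terminal vinyl carbon C4 while the chlorine-bearing C2 bonds to the internal carbon C3 in a single, asynchronous [π2s+π2a] event. The closest known reaction type is the cycloaddition of alkyl(chloro)ketenes, made by dehydrochlorination of 2-chloroalkanoyl chlorides, to simple alkenes to give 2-chlorocyclobutanones. The four-membered ring is closed intermolecularly by [2+2] annulation, both ring bonds (C1–C4 and C2–C3) arising in the same step. C3 is set by C7: with C7–H lying close to the plane of the vinyl group the aryl ring screens one π-face and the ketene should add to the other, which turns (S)-C7 into (R)-C3, whereas C2 forms as an epimer mixture that is erased in step 9. The step needs regioselectivity, secured by the polarity of the ketene and by positive charge building up on the more substituted C3, π-facial selectivity, which rests on C7 alone, and chemoselectivity for the alkene over the ether oxygen, secured by the bulky, weakly basic silyl ether. Chlorine raises the electrophilicity of the ketene, and slow addition of 11 at high alkene concentration should hold back ketene self-condensation.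

Step 8
Reactants: 13 (2RS,3R)-2-chloro-2-[4-(tert-butyldimethylsilyloxy)-3-methoxybenzyl]-3-[(S)-(tert-butyldimethylsilyloxy)(3,4-dimethoxyphenyl)methyl]cyclobutan-1-one
Product: 14 (3RS,4R)-3-chloro-3-[4-(tert-butyldimethylsilyloxy)-3-methoxybenzyl]-4-[(S)-(tert-butyldimethylsilyloxy)(3,4-dimethoxyphenyl)methyl]oxolan-2-one
Conditions: mCPBA, CH2Cl2, 0 °C → rt
Reagents that add atoms: 3-chloroperoxybenzoic acid (mCPBA), O=C(OO)c1cccc(Cl)c1
Why: Baeyer–Villiger oxidation driven by release of cyclobutanone strain: in the Criegee adduct the chlorine-bearing C2 is a poor migrating group, so the C4 methylene should migrate and oxygen enters between C1 and C4, with C3 and C7 not involved.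

Step 9
Reactants: 14 (3RS,4R)-3-chloro-3-[4-(tert-butyldimethylsilyloxy)-3-methoxybenzyl]-4-[(S)-(tert-butyldimethylsilyloxy)(3,4-dimethoxyphenyl)methyl]oxolan-2-one
Product: 16 (3R,4R)-3-[4-(tert-butyldimethylsilyloxy)-3-methoxybenzyl]-4-[(S)-(tert-butyldimethylsilyloxy)(3,4-dimethoxyphenyl)methyl]oxolan-2-one, via cis lactone 15 (not isolated)
Conditions: Bu3SnH, AIBN (cat.), PhMe, 85 °C; then DBU, 80 °C
Reagents that add atoms: none
Why: Radical dehalogenation by the tin hydride chain removes the tertiary α-chlorine, hydrogen transfer to the C2 radical occurring mainly anti to the C3 substituent (cis lactone), and DBU then epimerises the acidic C2–H to the thermodynamically preferred trans lactone with (R)-C2, as is usual for α,β-disubstituted butyrolactones.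

Step 10
Reactants: 16 (3R,4R)-3-[4-(tert-butyldimethylsilyloxy)-3-methoxybenzyl]-4-[(S)-(tert-butyldimethylsilyloxy)(3,4-dimethoxyphenyl)methyl]oxolan-2-one
Product: 17 (3R,4R)-4-[(S)-(3,4-dimethoxyphenyl)(hydroxy)methyl]-3-(4-hydroxy-3-methoxybenzyl)oxolan-2-one (target)
Conditions: TBAF, AcOH (1:1), THF, 0 °C → rt
Reagents that add atoms: none
Why: Fluoride-mediated desilylation should cleave the aryl and the benzylic silyl ether in one operation, the acetic acid buffer keeping the medium near neutral so that the C7 alkoxide cannot transacylate the lactone, C2 cannot epimerise and the electron-rich benzylic alcohol does not ionise.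

Compound list
1 | veratraldehyde (3,4-dimethoxybenzaldehyde) | COc1ccc(C=O)cc1OC | starting material
2 | vinylmagnesium bromide | C=C[Mg]Br | starting material
3 | rac-1-(3,4-dimethoxyphenyl)prop-2-en-1-ol | C=CC(O)c1ccc(OC)c(OC)c1 | intermediate
4 | (S)-1-(3,4-dimethoxyphenyl)prop-2-en-1-ol | C=C[C@H](O)c1ccc(OC)c(OC)c1 | intermediate
5 | (S)-tert-butyl{[1-(3,4-dimethoxyphenyl)prop-2-en-1-yl]oxy}dimethylsilane | C=C[C@H](O[Si](C)(C)C(C)(C)C)c1ccc(OC)c(OC)c1 | intermediate
6 | dihydroferulic acid [3-(4-hydroxy-3-methoxyphenyl)propanoic acid] | COc1cc(CCC(=O)O)ccc1O | starting material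
7 | tert-butyldimethylsilyl 3-[4-(tert-butyldimethylsilyloxy)-3-methoxyphenyl]propanoate | COc1cc(CCC(=O)O[Si](C)(C)C(C)(C)C)ccc1O[Si](C)(C)C(C)(C)C | intermediate
8 | 3-[4-(tert-butyldimethylsilyloxy)-3-methoxyphenyl]propanoic acid | COc1cc(CCC(=O)O)ccc1O[Si](C)(C)C(C)(C)C | intermediate
9 | dilithium enediolate of 8 | COc1cc(CC=C(O[Li])O[Li])ccc1O[Si](C)(C)C(C)(C)C | intermediate
10 | rac-2-chloro-3-[4-(tert-butyldimethylsilyloxy)-3-methoxyphenyl]propanoic acid | COc1cc(CC(Cl)C(=O)O)ccc1O[Si](C)(C)C(C)(C)C | intermediate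
11 | rac-2-chloro-3-[4-(tert-butyldimethylsilyloxy)-3-methoxyphenyl]propanoyl chloride | COc1cc(CC(Cl)C(Cl)=O)ccc1O[Si](C)(C)C(C)(C)C | intermediate
12 | [4-(tert-butyldimethylsilyloxy)-3-methoxybenzyl](chloro)ketene | COc1cc(CC(Cl)=C=O)ccc1O[Si](C)(C)C(C)(C)C | intermediate
13 | (2RS,3R)-2-chloro-2-[4-(tert-butyldimethylsilyloxy)-3-methoxybenzyl]-3-[(S)-(tert-butyldimethylsilyloxy)(3,4-dimethoxyphenyl)methyl]cyclobutan-1-one | COc1cc(CC2(Cl)C(=O)C[C@@H]2[C@H](O[Si](C)(C)C(C)(C)C)c2ccc(OC)c(OC)c2)ccc1O[Si](C)(C)C(C)(C)C | intermediate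
14 | (3RS,4R)-3-chloro-3-[4-(tert-butyldimethylsilyloxy)-3-methoxybenzyl]-4-[(S)-(tert-butyldimethylsilyloxy)(3,4-dimethoxyphenyl)methyl]oxolan-2-one | COc1cc(CC2(Cl)C(=O)OC[C@@H]2[C@H](O[Si](C)(C)C(C)(C)C)c2ccc(OC)c(OC)c2)ccc1O[Si](C)(C)C(C)(C)C | intermediate
15 | (3S,4R)-3-[4-(tert-butyldimethylsilyloxy)-3-methoxybenzyl]-4-[(S)-(tert-butyldimethylsilyloxy)(3,4-dimethoxyphenyl)methyl]oxolan-2-one (cis lactone) | COc1cc(C[C@@H]2C(=O)OC[C@@H]2[C@H](O[Si](C)(C)C(C)(C)C)c2ccc(OC)c(OC)c2)ccc1O[Si](C)(C)C(C)(C)C | intermediate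
16 | (3R,4R)-3-[4-(tert-butyldimethylsilyloxy)-3-methoxybenzyl]-4-[(S)-(tert-butyldimethylsilyloxy)(3,4-dimethoxyphenyl)methyl]oxolan-2-one (trans lactone) | COc1cc(C[C@H]2C(=O)OC[C@@H]2[C@H](O[Si](C)(C)C(C)(C)C)c2ccc(OC)c(OC)c2)ccc1O[Si](C)(C)C(C)(C)C | intermediate
17 | (3R,4R)-4-[(S)-(3,4-dimethoxyphenyl)(hydroxy)methyl]-3-(4-hydroxy-3-methoxybenzyl)oxolan-2-one | COc1cc(C[C@H]2C(=O)OC[C@@H]2[C@H](O)c2ccc(OC)c(OC)c2)ccc1O | target

Total step count: 10. Longest linear sequence: 7 steps (steps 4–10 from dihydroferulic acid; equally steps 1–3 and 7–10 from veratraldehyde).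

Steps most likely to fail

Step 7. The unactivated vinyl group may add too slowly, so that the ketene is lost to self-condensation, and C7 may discriminate the two alkene faces only partly. Minor C3-epimeric material would be removed at 16. The fallback sets out from 5 and comes back at 16; it brings in the ring with the smaller and far more electrophilic dichloroketene and attaches the benzyl group afterwards. Dichloroketene (Cl3CCOCl, Zn–Cu couple, Et2O/DME) should add to 5 to give (3R)-2,2-dichloro-3-[(S)-(tert-butyldimethylsilyloxy)(3,4-dimethoxyphenyl)methyl]cyclobutan-1-one F1. Baeyer–Villiger oxidation (mCPBA) with migration of the CH2 carbon should give the 3,3-dichloro lactone F2, and Zn dust/AcOH should give (4R)-4-[(S)-(tert-butyldimethylsilyloxy)(3,4-dimethoxyphenyl)methyl]oxolan-2-one F3, at which stage C3 epimers can be separated. The alkylating agent is made from commercial vanillin: silylation (TBSCl, imidazole) to 4-(tert-butyldimethylsilyloxy)-3-methoxybenzaldehyde F4, NaBH4 reduction to 4-(tert-butyldimethylsilyloxy)-3-methoxybenzyl alcohol F5, and Appel bromination (CBr4, PPh3) to 4-(tert-butyldimethylsilyloxy)-3-methoxybenzyl bromide F6. Enolisation of F3 with LiN(SiMe3)2 (THF/DMPU, −78 °C) and alkylation with F6 anti to the C3 substituent should deliver trans lactone 16.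

Step 8. Migration of the chlorinated carbon C2 in place of C4, or peracid attack on the electron-rich rings, would divert the ring expansion. The fallback sets out from 13 and comes back at 16; the ring oxygen is introduced by cleaving an enol ether instead of by a peracid rearrangement. Zn dust/AcOH in THF should remove chlorine to give 2-[4-(tert-butyldimethylsilyloxy)-3-methoxybenzyl]-3-[(S)-(tert-butyldimethylsilyloxy)(3,4-dimethoxyphenyl)methyl]cyclobutan-1-one F7. LiN(iPr)2 with Me3SiCl present (THF, −78 °C) should enolise towards the unhindered C4 methylene and give the 1-(trimethylsilyloxy)cyclobutene F8 with the C1=C4 double bond. Titrated ozone (CH2Cl2/MeOH, −78 °C) followed by NaBH4 should cleave C1=C4 to the C1 acid and the C4 alcohol, hydroxy acid F9, which lactonises on acidification. DBU equilibration as in step 9 then leads to 16.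

Step 5. The dianion may be chlorinated twice, or the product may lose HCl to a cinnamate under the basic conditions. The fallback sets out from 8 and comes back at 10; chlorination is done on a neutral, isolable ketene acetal with a closed-shell chlorine electrophile. Acid 8 is converted with LiN(iPr)2 (2.2 equiv) and Me3SiCl into the bis(trimethylsilyl) ketene acetal F10. N-Chlorosuccinimide (THF, −78 → 0 °C) should give trimethylsilyl 2-chloro-3-[4-(tert-butyldimethylsilyloxy)-3-methoxyphenyl]propanoate F11, and mild aqueous work-up hydrolyses the silyl ester to 10.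

Further compounds
F1 | step 7 | (3R)-2,2-dichloro-3-[(S)-(tert-butyldimethylsilyloxy)(3,4-dimethoxyphenyl)methyl]cyclobutan-1-one | ClC1(Cl)C(=O)C[C@@H]1[C@H](O[Si](C)(C)C(C)(C)C)c2ccc(OC)c(OC)c2
F2 | step 7 | (4R)-3,3-dichloro-4-[(S)-(tert-butyldimethylsilyloxy)(3,4-dimethoxyphenyl)methyl]oxolan-2-one | ClC1(Cl)C(=O)OC[C@@H]1[C@H](O[Si](C)(C)C(C)(C)C)c2ccc(OC)c(OC)c2
F3 | step 7 | (4R)-4-[(S)-(tert-butyldimethylsilyloxy)(3,4-dimethoxyphenyl)methyl]oxolan-2-one | C1C(=O)OC[C@@H]1[C@H](O[Si](C)(C)C(C)(C)C)c2ccc(OC)c(OC)c2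
F4 | step 7 | 4-(tert-butyldimethylsilyloxy)-3-methoxybenzaldehyde | COc1cc(C=O)ccc1O[Si](C)(C)C(C)(C)C
F5 | step 7 | 4-(tert-butyldimethylsilyloxy)-3-methoxybenzyl alcohol | COc1cc(CO)ccc1O[Si](C)(C)C(C)(C)C
F6 | step 7 | 4-(tert-butyldimethylsilyloxy)-3-methoxybenzyl bromide | COc1cc(CBr)ccc1O[Si](C)(C)C(C)(C)C
F7 | step 8 | 2-[4-(tert-butyldimethylsilyloxy)-3-methoxybenzyl]-3-[(S)-(tert-butyldimethylsilyloxy)(3,4-dimethoxyphenyl)methyl]cyclobutan-1-one (C2 epimers, C3 as in 13) | COc1cc(CC2C(=O)C[C@@H]2[C@H](O[Si](C)(C)C(C)(C)C)c2ccc(OC)c(OC)c2)ccc1O[Si](C)(C)C(C)(C)C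
F8 | step 8 | 1-(trimethylsilyloxy)cyclobutene from F7 with the C1=C4 double bond (C2 epimers) | COc1cc(CC2C(O[Si](C)(C)C)=C[C@@H]2[C@H](O[Si](C)(C)C(C)(C)C)c2ccc(OC)c(OC)c2)ccc1O[Si](C)(C)C(C)(C)C
F9 | step 8 | (3R,4S)-2-[4-(tert-butyldimethylsilyloxy)-3-methoxybenzyl]-4-(tert-butyldimethylsilyloxy)-4-(3,4-dimethoxyphenyl)-3-(hydroxymethyl)butanoic acid (C2 epimers) | COc1cc(CC(C(=O)O)[C@H](CO)[C@H](O[Si](C)(C)C(C)(C)C)c2ccc(OC)c(OC)c2)ccc1O[Si](C)(C)C(C)(C)C
F10 | step 5 | bis(trimethylsilyl) ketene acetal of 8 | COc1cc(CC=C(O[Si](C)(C)C)O[Si](C)(C)C)ccc1O[Si](C)(C)C(C)(C)C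
F11 | step 5 | trimethylsilyl 2-chloro-3-[4-(tert-butyldimethylsilyloxy)-3-methoxyphenyl]propanoate | COc1cc(CC(Cl)C(=O)O[Si](C)(C)C)ccc1O[Si](C)(C)C(C)(C)C
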